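## The problem

The target **15** is a (2S)-flavanone of the pinostrobin type (5-OH, 7-OMe, unsubstituted ring B) whose ring A is fully substituted. C6 and C8 each carry a 2-hydroxy-5-(2-hydroxybenzyl)benzyl arm (rings D and E), so the molecule holds four diarylmethane methylenes, two of them on a phloroglucinol-type ring, and five free phenols. The only stereocentre is C2, a benzylic ether carbon β to the C4 ketone; no other centre can relay to it, so it must be set by a catalyst or bought, and once the ketone exists it can be lost by retro-oxa-Michael opening to the chalcone under base or hot acid. The phenols are electron-rich and oxidisable, and the C2–O1 bond is a benzylic ether that will not stand vigorous reduction, so the end game has to be neutral and mild. Ring A must receive two bulky benzyl groups on carbon, not oxygen, and each arm needs its inner methylene ortho and its outer methylene para to the ring D oxygen. The feature that opens the molecule is ring C: O1, C8a, C4a and C4 are the four atoms of an ortho-quinone methide heterodiene, and C2–C3 with its phenyl group is styrene. Because C5 and C8a both bear oxygen, the aldehyde behind that quinone methide is mirror-symmetric, so either hydroxyl closes to the same ring, and because C6 and C8 already carry the arms, ring A offers no free carbon to the cationic intermediate.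

## Retrosynthesis

**15 from 14.** Only the four O–benzyl bonds of the arm phenols are cut. Benzyl is preferred to acetal or silyl protection because the arms must pass through three acidic steps (5, 6 and 7) and then come off under neutral hydrogenolysis, which the flavanone tolerates. The C5 hydroxyl stays free throughout: it is one of the two equivalent hydroxyls of **8**, and in **14** it is hydrogen-bonded to the ketone.

**14 from 13 from 12.** No skeletal bond is cut; C4 is taken back from ketone to alcohol **13** and to methyl ether **12**. The ketone is introduced as late as possible because flavan **12** has no carbonyl group and therefore cannot open by retro-oxa-Michael reaction, so C2 is configurationally safe during the acid chemistry. The forward steps must exchange OMe for OH at a strongly stabilised benzylic position without touching C2, and then oxidise a benzylic alcohol under neutral conditions.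

**12 from 8 and 9.** O1–C2 and C3–C4 are cut in a retro-[4+2], which removes ring C and both stereocentres and leaves the achiral, symmetric aldehyde **8** and styrene **9**. The neighbouring cut, O1–C2 alone (chalcone and oxa-Michael closure), would need an acetophenone, an aldol condensation and an asymmetric cyclisation whose product racemises by the reverse reaction. Cutting the arms before ring C would leave C6 and C8 of a phloroglucinol ring open to the quinone methide. The forward reaction must generate the methoxy quinone methide **11** from **8** through acetal **10**, add styrene with the oxygen at the benzylic carbon, and discriminate the faces of the alkene with a chiral counter-anion.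

**8 from 7 and two molecules of 6.** The two ring A–CH2 bonds are cut. Alkylating the phenolate of **7** with a benzylic bromide would divide between oxygen and carbon. An acid-catalysed Friedel–Crafts reaction with the benzylic alcohol **6** can only end on carbon, and **7** has exactly two free ring positions, both strongly activated. The precursors are a catalogue aldehyde and one arm used twice. The forward step needs the arm cation to be taken by **7** faster than by another molecule of **6**.

**6 from 5, and 5 from 4 and 2.** The alcohol is the reduced form of aldehyde **5**. In **5** the bond between ring D and the outer methylene is cut to the aryl boronate **4** and the benzylic bromide **2**. A Suzuki–Miyaura coupling fixes the regiochemistry (para to the ring D oxygen, ortho to the ring E oxygen) by the positions of boron and bromine, which an electrophilic benzylation of a phenol could not guarantee. **4** comes from bromide **3** by borylation and **2** from alcohol **1**; **1**, **3**, **7** and **9** are purchased.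

## Roads not taken

Alternative 1: The cut is at both ring A–CH2/ring D bonds, made last on the intact flavanone. In the forward step, cathodic nickel catalysis would couple the two chloromethyl groups of (2S)-5-acetoxy-6,8-bis(chloromethyl)-7-methoxyflavanone A2 with two molecules of the ring D–E aryl bromide A3 to give the protected target A1, the 5-acetate and arm tetrakis(methoxymethyl) ether of **15**.
- Merits: C2 is bought with natural (S)-pinostrobin A4, the parent of A2, so no asymmetric step is needed. The route is convergent, and the ring D attachment point is fixed by the bromine of A3.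
- Weak points: A2 requires double chloromethylation of an acid- and base-sensitive flavanone, and benzylic chlorides flanked by oxygen on a phloroglucinol ring solvolyse very readily. Under reductive conditions such chlorides tend to homocouple or be reduced to methyl. The cathode produces base and low-valent nickel next to an aryl ketone, a phenyl acetate and an epimerisable C2. The coupling must succeed twice on neighbouring positions.
- Comparison: in stereochemical certainty this road is better than the chosen plan, whose key step is undemonstrated. The chosen plan sets against it that both ring A–CH2 bonds are made by Friedel–Crafts chemistry on a robust aldehyde before any stereocentre or flavanone exists, that the flavanone appears only in the last two, neutral steps, and that either enantiomer is accessible. The same bond set, in Friedel–Crafts form, is kept as the reserve for the key step.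

Alternative 2: The cut is at the two bonds between the outer methylene carbons and the ortho carbons of ring E. In the forward step, the bis(phenylthiomethyl) flavanone A6 would be S-chlorinated, the sulfonium captured by phenol A7 and deprotonated; each ylide would rearrange by a [2,3]-shift to give the bis-sulfide A5, which is then desulfurised.
- Merits: strictly ortho attachment to ring E, from the cheapest possible building block.
- Weak points: it addresses the easiest bond of the molecule. The two hard ring A–ring D links and the C2 stereocentre must already be present in A6. The amine base needed for ylide formation acts on a flavanone that can open to the chalcone. A5 forms as a mixture of epimers at the sulfur-bearing carbons. Reductive desulfurisation must spare an aryl ketone and the benzylic C2–O1 bond. The sequence is longer.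
- Comparison: its one advantage, ortho control, is already secured in the chosen plan by the Suzuki coupling of **4** with **2**, so nothing is gained.

Alternative 3: The cut is at C4a–C4, C3–C4 and O1–C2, with C4 coming from carbon monoxide. In the forward step, the iodoresorcinol A9, carbon monoxide A11 and phenylacetylene A10 would combine under palladium catalysis to the flavone A8.
- Merits: carbonylative annulation of ortho-iodophenols with aryl acetylenes is an established reaction type, so the ring-forming step stands on firmer precedent than the chosen key step. Three components are joined at once.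
- Weak points: A8 is flat, and C2 must then be created by an enantioselective 1,4-reduction of this hindered 5-hydroxyflavone. That transformation has thin precedent, must stop before the ketone is reduced, and gives a product that can racemise under hydridic, basic conditions. A9 is a hexasubstituted iodide flanked by two free hydroxyls, and five-membered (aurone) closure competes.
- Comparison: this road is better in the precedent for ring closure. The chosen plan sets against it that ring closure and creation of C2 are one event, at an oxidation level that needs only hydrolysis and alcohol oxidation afterwards, not a second, harder asymmetric step.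

Key step: step 6

Assumption: compounds **1**, **3**, **7** and **9** are taken as catalogue chemicals; **1** and **3** are otherwise one O-benzylation away from 2-hydroxybenzyl alcohol and 5-bromosalicylaldehyde.

Assumption: the sense of induction of the chiral acid in step 6 cannot be derived from first principles; the enantiomer of the acid is chosen to deliver the drawn configuration at C2.

## Route

Step 1
Reactants: 1 2-(benzyloxy)benzyl alcohol
Product: 2 2-(benzyloxy)benzyl bromide
Conditions: PBr3 (0.4 equiv), CH2Cl2, 0 °C to rt
Reagents that add atoms: phosphorus tribromide, BrP(Br)Br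
Why: Conversion of a benzylic alcohol into the bromide through its phosphite ester; the aryl benzyl ether is inert at this temperature and the bromide is used promptly.

Step 2
Reactants: 3 2-(benzyloxy)-5-bromobenzaldehyde
Product: 4 2-(benzyloxy)-5-(4,4,5,5-tetramethyl-1,3,2-dioxaborolan-2-yl)benzaldehyde
Conditions: B2pin2, Pd(dppf)Cl2 (3 mol %), KOAc, 1,4-dioxane, 85 °C
Reagents that add atoms: bis(pinacolato)diboron, CC1(C)OB(OC1(C)C)B1OC(C)(C)C(C)(C)O1
Why: Miyaura borylation of an aryl bromide; the weak acetate base spares the aldehyde and suppresses biaryl formation.

Step 3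
Reactants: 4 2-(benzyloxy)-5-(4,4,5,5-tetramethyl-1,3,2-dioxaborolan-2-yl)benzaldehyde; 2 2-(benzyloxy)benzyl bromide
Product: 5 2-(benzyloxy)-5-[2-(benzyloxy)benzyl]benzaldehyde
Conditions: Pd(PPh3)4 (3 mol %), K2CO3, DME/H2O, 80 °C
Reagents that add atoms: none
Why: Suzuki–Miyaura coupling of an arylboronic ester with a benzylic bromide, a standard route to diarylmethanes; the positions of boron and bromine fix the outer methylene para to the ring D oxygen and ortho to the ring E oxygen.

Step 4
Reactants: 5 2-(benzyloxy)-5-[2-(benzyloxy)benzyl]benzaldehyde
Product: 6 {2-(benzyloxy)-5-[2-(benzyloxy)benzyl]phenyl}methanol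
Conditions: NaBH4, MeOH/THF, 0 °C
Reagents that add atoms: none
Why: Borohydride reduction of an aromatic aldehyde; nothing else in 5 is reducible.

Step 5
Reactants: 7 2,6-dihydroxy-4-methoxybenzaldehyde; 6 {2-(benzyloxy)-5-[2-(benzyloxy)benzyl]phenyl}methanol (two molecules)
Product: 8 3,5-bis{2-(benzyloxy)-5-[2-(benzyloxy)benzyl]benzyl}-2,6-dihydroxy-4-methoxybenzaldehyde
Conditions: Sc(OTf)3 (10 mol %), MeNO2/CH2Cl2, 40 °C, 6 (2.3 equiv) added slowly
Reagents that add atoms: none
Why: Lewis acid-catalysed Friedel–Crafts benzylation with a benzylic alcohol, a reaction type established for ortho-oxygenated benzyl alcohols and phloroglucinol-type aryl carbonyl compounds: the ortho-alkoxybenzyl cation is taken by C3 and C5 of 7, the only free ring positions, each ortho or para to three oxygens and meta to the formyl group. Slow addition of 6 keeps the cation concentration low so that the far more nucleophilic ring of 7 should outrun ring E of a second molecule of 6.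

Step 6
Reactants: 8 3,5-bis{2-(benzyloxy)-5-[2-(benzyloxy)benzyl]benzyl}-2,6-dihydroxy-4-methoxybenzaldehyde; 9 styrene
Product: 12 (2S,4S)-6,8-bis{2-(benzyloxy)-5-[2-(benzyloxy)benzyl]benzyl}-4,7-dimethoxy-2-phenylchroman-5-ol (the 2,4-cis 4-methoxyflavan), via dimethyl acetal 10 (not isolated), via methoxy ortho-quinone methide 11 (not isolated)
Conditions: HC(OMe)3 (3 equiv), styrene (5 equiv), 3,3'-bis(2,4,6-triisopropylphenyl)-1,1'-binaphthyl-2,2'-diyl N-triflylphosphoramide (10 mol %, the enantiomer that gives the (2S) product), CH2Cl2, −20 to 0 °C
Reagents that add atoms: trimethyl orthoformate, COC(OC)OC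
Why: Proposed new method: the acid converts 8 with the orthoformate into acetal 10 and, by loss of methanol, into the aryl methoxycarbenium ion that is the O-protonated form of quinone methide 11, held as a contact ion pair with the chiral phosphoramide anion through the phenolic O–H. Styrene attacks C4 with its terminal carbon and the developing benzylic cation at C2 is taken by the phenolic oxygen, a concerted but asynchronous inverse-demand oxa-[4+2] cycloaddition that closes ring C as a six-membered pyran. The closest known reactions are the chiral Brønsted acid-catalysed [4+2] of ortho-quinone methides from ortho-hydroxybenzyl alcohols with styrenes and the racemic acid-catalysed union of salicylaldehydes, orthoformates and styrenes to 2,4-cis-4-alkoxyflavans; their combination on an aldehyde-derived, alkoxy-substituted quinone methide is new. C2 is set by the catalyst alone, the anion shielding one face of the heterodiene, while C4 should arise cis to the phenyl group through an endo-like approach and is of no consequence because it becomes the carbonyl carbon. Regiochemistry follows the polarisation of styrene, with its CH2 terminus going to C4 and oxygen to the benzylic carbon. Chemoselectivity rests on three features of 8: ring A has no free position, the arm rings are only anisole-like and cannot reach C4 intramolecularly without a meta-bridged ring, and the two hydroxyls are equivalent so that either closure gives 12. Ionisation of acetal 10 should be far easier than re-ionisation of ether 12, so the product should persist if the run is stopped when 10 is consumed.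

Step 7
Reactants: 12 (2S,4S)-6,8-bis{2-(benzyloxy)-5-[2-(benzyloxy)benzyl]benzyl}-4,7-dimethoxy-2-phenylchroman-5-ol
Product: 13 (2S)-6,8-bis{2-(benzyloxy)-5-[2-(benzyloxy)benzyl]benzyl}-7-methoxy-2-phenylchromane-4,5-diol (C4 epimers, either or both)
Conditions: TsOH·H2O (10 mol %), THF/H2O (4:1), rt
Reagents that add atoms: water, O
Why: SN1 solvolysis of a benzylic methyl ether whose cation is stabilised by O1, the C5 hydroxyl and the C7 methoxyl; water in large excess replaces methanol, and any flav-3-ene formed by loss of H3 is reprotonated to the same cation. C2 is not involved because its ether bond has no comparable stabilisation, and the configuration at C4 is irrelevant.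

Step 8
Reactants: 13 (2S)-6,8-bis{2-(benzyloxy)-5-[2-(benzyloxy)benzyl]benzyl}-7-methoxy-2-phenylchromane-4,5-diol
Product: 14 (2S)-6,8-bis{2-(benzyloxy)-5-[2-(benzyloxy)benzyl]benzyl}-5-hydroxy-7-methoxyflavanone
Conditions: MnO2 (activated, excess), CH2Cl2, rt
Reagents that add atoms: none
Why: MnO2 oxidation of a benzylic alcohol to the aryl ketone under neutral, heterogeneous conditions, which avoid the retro-oxa-Michael opening that would racemise C2; the C4 stereocentre disappears and the C5 hydroxyl becomes hydrogen-bonded to the new carbonyl.

Step 9
Reactants: 14 (2S)-6,8-bis{2-(benzyloxy)-5-[2-(benzyloxy)benzyl]benzyl}-5-hydroxy-7-methoxyflavanone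
Product: 15 (2S)-5-hydroxy-6,8-bis[2-hydroxy-5-(2-hydroxybenzyl)benzyl]-7-methoxyflavanone, 5''-(2''''-hydroxybenzyl)uvarinol
Conditions: H2 (1 atm), Pd/C (10 wt %), EtOAc/MeOH, rt
Reagents that add atoms: none
Why: Hydrogenolysis of aryl benzyl ethers over Pd/C at ambient pressure should be much faster than cleavage of the cyclic benzylic C2–O1 ether or reduction of the hydrogen-bonded aryl ketone, as is routine in flavanone work; the neutral medium leaves C2 untouched.

## Compound list

1 | 2-(benzyloxy)benzyl alcohol | OCc1ccccc1OCc1ccccc1 | starting material
2 | 2-(benzyloxy)benzyl bromide | BrCc1ccccc1OCc1ccccc1 | intermediate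
3 | 2-(benzyloxy)-5-bromobenzaldehyde | O=Cc1cc(Br)ccc1OCc1ccccc1 | starting material
4 | 2-(benzyloxy)-5-(4,4,5,5-tetramethyl-1,3,2-dioxaborolan-2-yl)benzaldehyde | O=Cc1cc(B2OC(C)(C)C(C)(C)O2)ccc1OCc1ccccc1 | intermediate
5 | 2-(benzyloxy)-5-[2-(benzyloxy)benzyl]benzaldehyde | O=Cc1cc(Cc2ccccc2OCc2ccccc2)ccc1OCc1ccccc1 | intermediate
6 | {2-(benzyloxy)-5-[2-(benzyloxy)benzyl]phenyl}methanol | OCc1cc(Cc2ccccc2OCc2ccccc2)ccc1OCc1ccccc1 | intermediate
7 | 2,6-dihydroxy-4-methoxybenzaldehyde | O=Cc1c(O)cc(OC)cc1O | starting material
8 | 3,5-bis{2-(benzyloxy)-5-[2-(benzyloxy)benzyl]benzyl}-2,6-dihydroxy-4-methoxybenzaldehyde | O=Cc1c(O)c(Cc2cc(Cc3ccccc3OCc3ccccc3)ccc2OCc2ccccc2)c(OC)c(Cc2cc(Cc3ccccc3OCc3ccccc3)ccc2OCc2ccccc2)c1O | intermediate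
9 | styrene | C=Cc1ccccc1 | starting material
10 | dimethyl acetal of 8, 2-(dimethoxymethyl)-4,6-bis{2-(benzyloxy)-5-[2-(benzyloxy)benzyl]benzyl}-5-methoxybenzene-1,3-diol | COC(OC)c1c(O)c(Cc2cc(Cc3ccccc3OCc3ccccc3)ccc2OCc2ccccc2)c(OC)c(Cc2cc(Cc3ccccc3OCc3ccccc3)ccc2OCc2ccccc2)c1O | intermediate (not isolated)
11 | methoxy ortho-quinone methide, 2,4-bis{2-(benzyloxy)-5-[2-(benzyloxy)benzyl]benzyl}-5-hydroxy-3-methoxy-6-(methoxymethylidene)cyclohexa-2,4-dien-1-one (reacts as its O-protonated ion pair with the catalyst anion) | COC=C1C(=O)C(Cc2cc(Cc3ccccc3OCc3ccccc3)ccc2OCc2ccccc2)=C(OC)C(Cc2cc(Cc3ccccc3OCc3ccccc3)ccc2OCc2ccccc2)=C1O | intermediate (not isolated)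
12 | (2S,4S)-6,8-bis{2-(benzyloxy)-5-[2-(benzyloxy)benzyl]benzyl}-4,7-dimethoxy-2-phenylchroman-5-ol (2,4-cis) | CO[C@H]1C[C@@H](c2ccccc2)Oc2c(Cc3cc(Cc4ccccc4OCc4ccccc4)ccc3OCc3ccccc3)c(OC)c(Cc3cc(Cc4ccccc4OCc4ccccc4)ccc3OCc3ccccc3)c(O)c12 | intermediate
13 | (2S)-6,8-bis{2-(benzyloxy)-5-[2-(benzyloxy)benzyl]benzyl}-7-methoxy-2-phenylchromane-4,5-diol (C4 unassigned, epimer mixture) | OC1C[C@@H](c2ccccc2)Oc2c(Cc3cc(Cc4ccccc4OCc4ccccc4)ccc3OCc3ccccc3)c(OC)c(Cc3cc(Cc4ccccc4OCc4ccccc4)ccc3OCc3ccccc3)c(O)c12 | intermediate
14 | (2S)-6,8-bis{2-(benzyloxy)-5-[2-(benzyloxy)benzyl]benzyl}-5-hydroxy-7-methoxyflavanone | O=C1C[C@@H](c2ccccc2)Oc2c(Cc3cc(Cc4ccccc4OCc4ccccc4)ccc3OCc3ccccc3)c(OC)c(Cc3cc(Cc4ccccc4OCc4ccccc4)ccc3OCc3ccccc3)c(O)c12 | intermediate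
15 | (2S)-5-hydroxy-6,8-bis[2-hydroxy-5-(2-hydroxybenzyl)benzyl]-7-methoxyflavanone, 5''-(2''''-hydroxybenzyl)uvarinol | O=C1C[C@@H](c2ccccc2)Oc2c(Cc3cc(Cc4ccccc4O)ccc3O)c(OC)c(Cc3cc(Cc4ccccc4O)ccc3O)c(O)c12 | target

## Step count and least certain steps

Total: 9 steps. Longest linear sequence: 8 steps (steps 2 to 9, from 3 to 15); step 1 is a one-step branch.

**Step 6 (key step).**
- Enantiofacial discrimination may be poor, because the highly stabilised methoxycarbenium ion is only loosely associated with the anion.
- Product 12 may re-ionise at C4 under the same acid, followed by a second annulation through the C5 hydroxyl or by alkene–cation dimerisation through the flav-3-ene.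
- Styrene may oligomerise under the acid.
- Arm rings may capture the cation intermolecularly.
- Fallback (known chemistry, the bond set of Alternative 1 in Friedel–Crafts form): it sets out from alcohol 6 and returns at 14. Natural (S)-pinostrobin F1 is benzylated at C6 and C8 with 6 (2.3 equiv, added slowly) under Lewis acid mediation (ZnCl2 in dioxane, or Sc(OTf)3 as in step 5). This is the Friedel–Crafts coupling of ortho-oxygenated benzyl alcohols with 5,7-dioxygenated flavanones, and it gives 14 directly; step 9 then follows unchanged. The stereocentre is bought instead of made, at the price of exposing the flavanone to Lewis acid, so the lowest workable temperature would be used and the optical purity of 14 checked.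

**Step 5.**
- Alcohol 6 may alkylate itself at the free para position of ring E in competition with 7.
- The second, more hindered benzylation may be incomplete.
- Once both positions are filled, ipso attack at C1 with loss of the formyl group may occur.
- Benzyl groups may migrate under the Lewis acid.
- Fallback: it sets out from 3, 7 and 2 and returns at 8, building the arms in two stages so that the electrophile has no nucleophilic ring. Aldehyde 3 is reduced (NaBH4, MeOH) to 2-(benzyloxy)-5-bromobenzyl alcohol F2. F2 benzylates 7 under the conditions of step 5 to give 3,5-bis[2-(benzyloxy)-5-bromobenzyl]-2,6-dihydroxy-4-methoxybenzaldehyde F3. Bromide 2 is borylated (B2pin2, Pd(dppf)Cl2, KOAc) to 2-[2-(benzyloxy)benzyl]-4,4,5,5-tetramethyl-1,3,2-dioxaborolane F4. A double Suzuki–Miyaura coupling of F3 with F4 (Pd(OAc)2, SPhos, K3PO4, toluene/H2O, 90 °C) gives 8.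

**Step 7.**
- The C4 cation may lose H3 to the flav-3-ene faster than it is hydrated, and the alkene may then be captured by a second cation (dimerisation) or aromatised.
- Fallback: it sets out from 12 and returns at 14, replacing solvolysis by oxidation. DDQ in wet CH2Cl2 at 0 °C abstracts hydride from C4–H, the most activated benzylic position (three ring oxygens plus the methoxy group); water adds to the oxocarbenium ion and the hemiketal collapses to ketone 14 with loss of methanol. This is the known oxidation of electron-rich benzylic ethers to carbonyl compounds, and it also makes step 8 unnecessary.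

**Step 9.**
- Over-reduction may occur: hydrogenolysis of the benzylic C2–O1 bond to a dihydrochalcone, or reduction of the ketone, before the fourth benzyl group is gone.
- Fallback: it sets out from 14 and returns at 15 by non-reductive Lewis acid cleavage, BCl3 with pentamethylbenzene as cation scavenger in CH2Cl2 at −78 °C. This is a known method for aryl benzyl ethers that leaves ketones, the aryl methyl ether and benzylic C–O bonds of this type alone.

## Further compounds

F1 | step 6 | (S)-pinostrobin, (2S)-5-hydroxy-7-methoxyflavanone | O=C1C[C@@H](c2ccccc2)Oc2cc(OC)cc(O)c12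
F2 | step 5 | 2-(benzyloxy)-5-bromobenzyl alcohol | OCc1cc(Br)ccc1OCc1ccccc1
F3 | step 5 | 3,5-bis[2-(benzyloxy)-5-bromobenzyl]-2,6-dihydroxy-4-methoxybenzaldehyde | O=Cc1c(O)c(Cc2cc(Br)ccc2OCc2ccccc2)c(OC)c(Cc2cc(Br)ccc2OCc2ccccc2)c1O
F4 | step 5 | 2-[2-(benzyloxy)benzyl]-4,4,5,5-tetramethyl-1,3,2-dioxaborolane | CC1(C)OB(Cc2ccccc2OCc2ccccc2)OC1(C)C
F0 | step 7 | none | none
F0 | step 9 | none | none
A1 | alternative 1 | (2S)-5-acetoxy-7-methoxy-6,8-bis{2-(methoxymethoxy)-5-[2-(methoxymethoxy)benzyl]benzyl}flavanone | O=C1C[C@@H](c2ccccc2)Oc2c(Cc3cc(Cc4ccccc4OCOC)ccc3OCOC)c(OC)c(Cc3cc(Cc4ccccc4OCOC)ccc3OCOC)c(OC(C)=O)c12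
A2 | alternative 1 | (2S)-5-acetoxy-6,8-bis(chloromethyl)-7-methoxyflavanone | O=C1C[C@@H](c2ccccc2)Oc2c(CCl)c(OC)c(CCl)c(OC(C)=O)c12
A3 | alternative 1 | 2-bromo-1-(methoxymethoxy)-4-[2-(methoxymethoxy)benzyl]benzene | COCOc1ccc(Cc2ccccc2OCOC)cc1Br
A4 | alternative 1 | (S)-pinostrobin | O=C1C[C@@H](c2ccccc2)Oc2cc(OC)cc(O)c12
A5 | alternative 2 | (2S)-6,8-bis{5-[(2-hydroxyphenyl)(phenylthio)methyl]-2-(methoxymethoxy)benzyl}-7-methoxy-5-(methoxymethoxy)flavanone (mixed epimers at the sulfur-bearing carbons) | O=C1C[C@@H](c2ccccc2)Oc2c(Cc3cc(C(Sc4ccccc4)c4ccccc4O)ccc3OCOC)c(OC)c(Cc3cc(C(Sc4ccccc4)c4ccccc4O)ccc3OCOC)c(OCOC)c12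
A6 | alternative 2 | (2S)-7-methoxy-5-(methoxymethoxy)-6,8-bis{2-(methoxymethoxy)-5-[(phenylthio)methyl]benzyl}flavanone | O=C1C[C@@H](c2ccccc2)Oc2c(Cc3cc(CSc4ccccc4)ccc3OCOC)c(OC)c(Cc3cc(CSc4ccccc4)ccc3OCOC)c(OCOC)c12
A7 | alternative 2 | phenol | Oc1ccccc1
A8 | alternative 3 | 5-hydroxy-7-methoxy-6,8-bis{2-(methoxymethoxy)-5-[2-(methoxymethoxy)benzyl]benzyl}flavone | O=c1cc(-c2ccccc2)oc2c(Cc3cc(Cc4ccccc4OCOC)ccc3OCOC)c(OC)c(Cc3cc(Cc4ccccc4OCOC)ccc3OCOC)c(O)c12
A9 | alternative 3 | 2-iodo-5-methoxy-4,6-bis{2-(methoxymethoxy)-5-[2-(methoxymethoxy)benzyl]benzyl}benzene-1,3-diol | Oc1c(I)c(O)c(Cc2cc(Cc3ccccc3OCOC)ccc2OCOC)c(OC)c1Cc1cc(Cc2ccccc2OCOC)ccc1OCOC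
A10 | alternative 3 | phenylacetylene | C#Cc1ccccc1
A11 | alternative 3 | carbon monoxide | [C-]#[O+]
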